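C2 is the stereocentre of the pyran ring. C1' to C6' is the side chain counted from C2.

**Plan**
1. Retrosynthetic cuts, in order: C6–OH back to C6–Br; the side-chain bond C2'–C3' (allylic CH2 to vinylic CH); C3=C4 of the pyran ring; the aryl ether bond C8a–O1; on the terpenoid half, C3'–I and C4'–CH3 back to a terminal alkyne.
2. Enabling feature: C2 of the pyran ring is fully substituted and holds two two-carbon arms, C3=C4 inside the ring and C1'–C2' outside it. Both can be read as the vinyl groups of one achiral divinyl carbinol, and the arm not used for the ring stays on C2 as a vinyl group.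
3. That vinyl group is the only monosubstituted, unconjugated C=C of the chromene half, and it sits on a carbon without hydrogen. One flask (hydroboration, then B-alkyl Suzuki–Miyaura coupling) therefore puts H on C1' and the whole C14 arm on C2', which completes the C26 skeleton with all three C=C bonds in place.
4. Forward order: divinyl carbinol, aryl ether (SNAr), styrene (Wittig), pyran ring by desymmetrising ring-closing metathesis. Separately, alkyne and (E)-alkenyl iodide from dihydro-β-ionone, which brings the cyclohexene ring ready-made. Then coupling, then Br to OH.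
5. Stereochemistry: C2 (S) comes from the choice between the two enantiotopic vinyl groups by a chiral molybdenum alkylidene. The E C3'=C4' bond comes from syn methylalumination of the alkyne and is retained in the coupling.
6. Helpers: bromine at C6 activates the SNAr and masks the phenol; boron and iodine leave in the key step.

Key step: step 7

Assumption: the sense of induction of the molybdenum catalyst on triene 6 cannot be read from a mnemonic. The two diolate enantiomers are equally purchasable; the one that gives 7 is chosen by a test run.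

Step 1
Reactants: 1 but-3-en-2-one (methyl vinyl ketone)
Product: 2 3-methylpenta-1,4-dien-3-ol
Conditions: CH2=CHMgBr, THF, −78 to 0 °C; then H2O
Reagents that add atoms: vinylmagnesium bromide, C=C[Mg]Br
Why: 1,2-Addition of a vinyl Grignard reagent to the ketone carbonyl, favoured over conjugate addition at low temperature, gives the tertiary carbinol, which is achiral because its two vinyl groups are identical.

Step 2
Reactants: 2 3-methylpenta-1,4-dien-3-ol; 3 5-bromo-2-fluorobenzaldehyde
Product: 5 5-bromo-2-[(3-methylpenta-1,4-dien-3-yl)oxy]benzaldehyde, via potassium alkoxide 4 (not isolated)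
Conditions: KHMDS, THF, −20 °C; then 3, THF–DMF, 0 °C to rt
Reagents that add atoms: none
Why: Nucleophilic aromatic substitution by addition–elimination: fluoride ortho to the formyl group and para to bromine is displaced by the tertiary alkoxide, the carbinol C–O bond is not touched, and C–Br, meta to the formyl group, is not activated.

Step 3
Reactants: 5 5-bromo-2-[(3-methylpenta-1,4-dien-3-yl)oxy]benzaldehyde
Product: 6 4-bromo-2-ethenyl-1-[(3-methylpenta-1,4-dien-3-yl)oxy]benzene
Conditions: Ph3PCH3Br, KOtBu, THF, 0 °C
Reagents that add atoms: methyltriphenylphosphonium bromide, C[P+](c1ccccc1)(c1ccccc1)c1ccccc1.[Br-]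
Why: Wittig methylenation of a non-enolisable aryl aldehyde runs under cold basic conditions that the acid- and heat-sensitive bis-allylic aryl ether tolerates.

Step 4
Reactants: 6 4-bromo-2-ethenyl-1-[(3-methylpenta-1,4-dien-3-yl)oxy]benzene
Product: 7 (2S)-6-bromo-2-ethenyl-2-methyl-2H-chromene
Conditions: Mo(N-2,6-iPr2C6H3)(CHCMe2Ph)[3,3'-tBu2-5,5',6,6'-Me4-1,1'-biphenyl-2,2'-diolate] (5 mol %, whichever enantiomer delivers the 2S chromene), C6H6, 0.05 M, 22 °C, N2, dark
Reagents that add atoms: none
Why: Catalytic asymmetric ring-closing metathesis, known as a desymmetrisation of gem-divinyl carbinol ethers and gem-divinyl quaternary carbons: the aryl-substituted molybdenum alkylidene formed at the styrene closes the six-membered pyran ring onto one of the two enantiotopic vinyl groups within the chiral diolate pocket, which fixes C2 as S, releases ethene and leaves the second vinyl group on C2.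

Step 5
Reactants: 8 4-(2,6,6-trimethylcyclohex-1-en-1-yl)butan-2-one (dihydro-β-ionone)
Product: 10 2-(but-3-yn-1-yl)-1,3,3-trimethylcyclohex-1-ene, via enol phosphate 9 (not isolated)
Conditions: LDA, THF, −78 °C; ClP(O)(OEt)2, −78 °C to rt; LDA (2.3 equiv), −78 °C to rt; H2O
Reagents that add atoms: none
Why: Methyl ketone to terminal alkyne conversion through the kinetic enol phosphate: LDA deprotonates the methyl side, O-phosphorylation traps the terminal enolate and excess LDA eliminates diethyl phosphate, while the tetrasubstituted ring alkene is inert.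

Step 6
Reactants: 10 2-(but-3-yn-1-yl)-1,3,3-trimethylcyclohex-1-ene
Product: 12 2-[(3E)-4-iodo-3-methylbut-3-en-1-yl]-1,3,3-trimethylcyclohex-1-ene, via alkenylalane 11 (not isolated)
Conditions: Me3Al (2 equiv), Cp2ZrCl2 (0.2 equiv), CH2Cl2, 0 °C to rt; then I2, THF, −30 °C
Reagents that add atoms: trimethylaluminium, C[Al](C)C; iodine, II
Why: Negishi carboalumination: zirconium-catalysed syn addition of Me–Al places aluminium on the terminal carbon cis to the new methyl group, and iodinolysis with retention gives the E iodide.

Step 7
Reactants: 7 (2S)-6-bromo-2-ethenyl-2-methyl-2H-chromene; 12 2-[(3E)-4-iodo-3-methylbut-3-en-1-yl]-1,3,3-trimethylcyclohex-1-ene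
Product: 14 (2S)-6-bromo-2-methyl-2-[(3E)-4-methyl-6-(2,6,6-trimethylcyclohex-1-en-1-yl)hex-3-en-1-yl]-2H-chromene, via B-alkyl-9-BBN 13 (not isolated)
Conditions: 9-BBN-H dimer (1.05 equiv B–H), THF, 0 °C to rt, dark; then 12 (1.15 equiv), PdCl2(dppf) (5 mol %), AsPh3, Cs2CO3, DMF–H2O, rt
Reagents that add atoms: none
Why: 9-BBN-H adds syn across the vinyl group of 7 through a four-centre transition state with boron on the terminal carbon C2' and hydrogen on C1', giving 13. Zerovalent palladium inserts into the C–I bond of 12, the hydroxide-activated borate of 13 hands its primary alkyl group to the alkenylpalladium iodide, and reductive elimination, fast on the wide-bite-angle dppf complex and so ahead of β-hydride loss, forms C2'–C3'. The closest known reaction type is the one-flask hydroboration/B-alkyl Suzuki–Miyaura coupling of a terminal alkene with an (E)-alkenyl iodide. No ring is closed and no stereocentre is made: C2 is a spectator two bonds from the carbon that bears boron, and all three palladium steps keep the geometry at the sp2 carbon, so the E double bond of 12 is carried over. The step needs site selectivity between two alkenes and two halides: the vinyl group is the only monosubstituted, unconjugated C=C whereas C3=C4 is a cis-disubstituted styrene shielded by the fully substituted C2, and the alkenyl C–I bond adds to palladium at room temperature far faster than the electron-rich aryl C6–Br bond, helped by a slight excess of 12. The fully substituted C2 also sends boron to the chain end, remote from O1, so no β-alkoxide elimination is possible, and palladium is added only when the vinyl group is used up, so the doubly allylic C2–O1 bond of 7 never meets zerovalent palladium and cannot ionise and racemise.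

Step 8
Reactants: 14 (2S)-6-bromo-2-methyl-2-[(3E)-4-methyl-6-(2,6,6-trimethylcyclohex-1-en-1-yl)hex-3-en-1-yl]-2H-chromene
Product: 17 (2S)-2-methyl-2-[(3E)-4-methyl-6-(2,6,6-trimethylcyclohex-1-en-1-yl)hex-3-en-1-yl]-2H-chromen-6-ol, via aryllithium 15 (not isolated), via lithium aryltrimethoxyborate 16 (not isolated)
Conditions: n-BuLi, THF, −78 °C; B(OMe)3, −78 to 0 °C; 30% H2O2, aq NaOH, 0 °C; pH 7 buffer
Reagents that add atoms: hydrogen peroxide, OO
Why: Bromine–lithium exchange, borylation and peroxide-induced 1,2-shift of the aryl group from boron to oxygen (boronate oxidation) replace Br by OH at low temperature under basic conditions that leave the three C=C bonds and C2 alone.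

**Compound list**
1 | but-3-en-2-one | CC(=O)C=C | starting material
2 | 3-methylpenta-1,4-dien-3-ol | C=CC(C)(O)C=C | intermediate
3 | 5-bromo-2-fluorobenzaldehyde | O=Cc1cc(Br)ccc1F | starting material
4 | potassium 3-methylpenta-1,4-dien-3-olate | [K+].[O-]C(C)(C=C)C=C | intermediate
5 | 5-bromo-2-[(3-methylpenta-1,4-dien-3-yl)oxy]benzaldehyde | O=Cc1cc(Br)ccc1OC(C)(C=C)C=C | intermediate
6 | 4-bromo-2-ethenyl-1-[(3-methylpenta-1,4-dien-3-yl)oxy]benzene | C=Cc1cc(Br)ccc1OC(C)(C=C)C=C | intermediate
7 | (2S)-6-bromo-2-ethenyl-2-methyl-2H-chromene | C=C[C@@]1(C)C=Cc2cc(Br)ccc2O1 | intermediate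
8 | 4-(2,6,6-trimethylcyclohex-1-en-1-yl)butan-2-one (dihydro-β-ionone) | CC(=O)CCC1=C(C)CCCC1(C)C | starting material
9 | diethyl 4-(2,6,6-trimethylcyclohex-1-en-1-yl)but-1-en-2-yl phosphate | C=C(CCC1=C(C)CCCC1(C)C)OP(=O)(OCC)OCC | intermediate
10 | 2-(but-3-yn-1-yl)-1,3,3-trimethylcyclohex-1-ene | C#CCCC1=C(C)CCCC1(C)C | intermediate
11 | dimethyl[(1E)-2-methyl-4-(2,6,6-trimethylcyclohex-1-en-1-yl)but-1-en-1-yl]alane | C[Al](C)/C=C(C)/CCC1=C(C)CCCC1(C)C | intermediate
12 | 2-[(3E)-4-iodo-3-methylbut-3-en-1-yl]-1,3,3-trimethylcyclohex-1-ene | I/C=C(C)/CCC1=C(C)CCCC1(C)C | intermediate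
13 | 9-{2-[(2S)-6-bromo-2-methyl-2H-chromen-2-yl]ethyl}-9-borabicyclo[3.3.1]nonane | B1(CC[C@@]2(C)C=Cc3cc(Br)ccc3O2)C2CCCC1CCC2 | intermediate
14 | (2S)-6-bromo-2-methyl-2-[(3E)-4-methyl-6-(2,6,6-trimethylcyclohex-1-en-1-yl)hex-3-en-1-yl]-2H-chromene | CC1=C(CC/C(C)=C/CC[C@@]2(C)C=Cc3cc(Br)ccc3O2)C(C)(C)CCC1 | intermediate
15 | the 6-lithio analogue of 14 (aryllithium) | CC1=C(CC/C(C)=C/CC[C@@]2(C)C=Cc3cc([Li])ccc3O2)C(C)(C)CCC1 | intermediate
16 | lithium trimethoxy(chromen-6-yl)borate derived from 15 | CC1=C(CC/C(C)=C/CC[C@@]2(C)C=Cc3cc([B-](OC)(OC)OC)ccc3O2)C(C)(C)CCC1.[Li+] | intermediate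
17 | (2S)-2-methyl-2-[(3E)-4-methyl-6-(2,6,6-trimethylcyclohex-1-en-1-yl)hex-3-en-1-yl]-2H-chromen-6-ol | CC1=C(CC/C(C)=C/CC[C@@]2(C)C=Cc3cc(O)ccc3O2)C(C)(C)CCC1 | target

Total step count: 8. Longest linear sequence: 6 steps (1, 2, 3, 4, 7, 8).

**Steps most likely to fail**

Step 4. The catalyst may discriminate poorly between the two enantiotopic vinyl groups. Turnover may also be so slow, both ring-closing partners being hindered, that the bis-allylic aryl ether ionises or undergoes a Claisen shift before it closes.
- The fallback sets out from 6 and comes back at 7.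
- Triene 6 is closed with the fast, achiral second-generation Grubbs catalyst (CH2Cl2, rt, dark) to racemic 6-bromo-2-ethenyl-2-methyl-2H-chromene F1.
- F1 is separated by preparative supercritical-fluid chromatography on a polysaccharide chiral phase into 7 and its mirror image (2R)-6-bromo-2-ethenyl-2-methyl-2H-chromene F2, which is set aside.
- Physical resolution thus replaces asymmetric catalysis.

Step 2. The hindered alkoxide may attack the formyl carbon, and Tishchenko-type hydride transfer between aldehyde molecules may then outrun ipso attack at C–F.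
- The fallback sets out from 2 (as its alkoxide 4) and comes back at 5.
- The formyl group is kept out of the substitution by using purchased 5-bromo-2-fluorobenzonitrile (N#Cc1cc(Br)ccc1F) as the electrophile, which should give 5-bromo-2-[(3-methylpenta-1,4-dien-3-yl)oxy]benzonitrile F3.
- DIBAL-H (toluene, −78 °C) followed by hydrolysis with buffered aqueous Rochelle salt then delivers aldehyde 5.

Step 7. Boron-to-palladium transfer may be sluggish. Palladium could then insert into the C6–Br bond and cross-link the chromene units, or the alkyl group could be lost by protodeboronation.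
- The fallback sets out from 7 and comes back at 14.
- Borane 13 is oxidised (NaBO3·4H2O, THF–H2O) to 2-[(2S)-6-bromo-2-methyl-2H-chromen-2-yl]ethan-1-ol F4.
- An Appel-type iodination (I2, PPh3, imidazole, CH2Cl2, 0 °C) gives (2S)-6-bromo-2-(2-iodoethyl)-2-methyl-2H-chromene F5.
- Zinc dust with LiCl (THF, rt) inserts only into the alkyl C–I bond to give {2-[(2S)-6-bromo-2-methyl-2H-chromen-2-yl]ethyl}zinc iodide F6.
- A Negishi coupling of F6 with 12 (PdCl2(dppf), THF, 0 °C to rt), in which transmetalation from zinc is fast, forms the same C2'–C3' bond and gives 14.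

**Further compounds**
F1 | step 4 | racemic 6-bromo-2-ethenyl-2-methyl-2H-chromene | C=CC1(C)C=Cc2cc(Br)ccc2O1
F2 | step 4 | (2R)-6-bromo-2-ethenyl-2-methyl-2H-chromene | C=C[C@]1(C)C=Cc2cc(Br)ccc2O1
F3 | step 2 | 5-bromo-2-[(3-methylpenta-1,4-dien-3-yl)oxy]benzonitrile | N#Cc1cc(Br)ccc1OC(C)(C=C)C=C
F4 | step 7 | 2-[(2S)-6-bromo-2-methyl-2H-chromen-2-yl]ethan-1-ol | OCC[C@@]1(C)C=Cc2cc(Br)ccc2O1
F5 | step 7 | (2S)-6-bromo-2-(2-iodoethyl)-2-methyl-2H-chromene | ICC[C@@]1(C)C=Cc2cc(Br)ccc2O1
F6 | step 7 | {2-[(2S)-6-bromo-2-methyl-2H-chromen-2-yl]ethyl}zinc iodide | I[Zn]CC[C@@]1(C)C=Cc2cc(Br)ccc2O1
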